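**Strategy.** Chromene numbering is used (O1, C2–C4 in lactone ring B; C4a–C8a in carbocycle ring A). Everything rests on cutting ring B at both ends of the enol double bond C4a=C8a that it shares with ring A: C4–C4a and O1–C8a. In a dearomatised acylphloroglucinol C4a is nucleophilic and C8a electrophilic; a pyrrolidine enaminone at C8a sharpens both. It is matched with (R)-4-phenyloxetan-2-one, whose benzylic carbon is electrophilic and whose carboxylate is set free on opening. One operation gives SN2 C-alkylation with inversion (4S), closure of ring B at the iminium carbon and loss of the amine. The precursor carries nitrogen, not oxygen, at C8a.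

Key step: step 6

Remark: (R)-2-methylbutanoic acid and (R)-3-hydroxy-3-phenylpropanoic acid are assumed to be purchasable in enantiopure form; 7, 8 and 13 are each drawn as one enol tautomer.

**Step 1**
Reactants: 1 phloroglucinol (benzene-1,3,5-triol); 2 (R)-2-methylbutanoic acid
Product: 4 (2R)-2-methyl-1-(2,4,6-trihydroxyphenyl)butan-1-one, via (R)-2-methylbutanoyl chloride 3 (not isolated)
Conditions: 2, (COCl)2, cat. DMF, CH2Cl2, 0 °C to rt; then 1, AlCl3 (3 equiv), PhNO2/CH2Cl2, 0 °C to rt; aq. HCl
Reagents that add atoms: none
Why: Friedel–Crafts acylation of the threefold-activated, symmetric arene by the acid chloride made in situ: all three ring carbons are equivalent, a second acylation is slowed by the deactivating ketone, and the α-stereocenter is carried through unchanged at low temperature.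

**Step 2**
Reactants: 4 (2R)-2-methyl-1-(2,4,6-trihydroxyphenyl)butan-1-one
Product: 5 (2R)-1-(2,6-dihydroxy-4-methoxyphenyl)-2-methylbutan-1-one
Conditions: Me2SO4 (1.0 equiv), K2CO3 (1.0 equiv), acetone, rt
Reagents that add atoms: dimethyl sulfate, COS(=O)(=O)OC
Why: Williamson ether synthesis under stoichiometric control: the 4-hydroxyl para to the ketone is the most acidic and the only one not held in a hydrogen bond to the carbonyl, so it is methylated first.

**Step 3**
Reactants: 5 (2R)-1-(2,6-dihydroxy-4-methoxyphenyl)-2-methylbutan-1-one; 6 prenyl bromide (1-bromo-3-methylbut-2-ene, 2.2 equiv)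
Product: 7 3-hydroxy-5-methoxy-2-[(2R)-2-methylbutanoyl]-6,6-bis(3-methylbut-2-en-1-yl)cyclohexa-2,4-dien-1-one
Conditions: NaOMe (2.2 equiv), MeOH, 0 °C to rt, slow addition of 6
Reagents that add atoms: none
Why: Dearomatising double C-alkylation of the phenoxide (Claisen-type C-allylation with an SN2 allylic halide): the two free ring carbons of 5 are equivalent for the first prenyl group, and the second should enter the same, now more electron-rich carbon, because a prenyl group on the other carbon would wedge the 4-methoxy group between two substituents; the resulting dienone cannot rearomatise and its triketone anion is inert to further C-alkylation.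

**Step 4**
Reactants: 7 3-hydroxy-5-methoxy-2-[(2R)-2-methylbutanoyl]-6,6-bis(3-methylbut-2-en-1-yl)cyclohexa-2,4-dien-1-one
Product: 8 3-hydroxy-2-[(2R)-2-methylbutanoyl]-6,6-bis(3-methylbut-2-en-1-yl)-5-(pyrrolidin-1-yl)cyclohexa-2,4-dien-1-one
Conditions: pyrrolidine (3 equiv), AcOH (1 equiv), toluene, 60 °C; pH 5 buffer wash
Reagents that add atoms: pyrrolidine, C1CCNC1
Why: Addition–elimination at a vinylogous ester (vinylogous transamidation): the methoxy-bearing ring carbon is the only position with a leaving group, so nitrogen is installed exactly at the future C8a and methanol is lost to give the more stable vinylogous amide.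

**Step 5**
Reactants: 9 (R)-3-hydroxy-3-phenylpropanoic acid
Product: 10 (R)-4-phenyloxetan-2-one
Conditions: PhSO2Cl (2 equiv), pyridine, 0 to 5 °C
Reagents that add atoms: none
Why: β-Lactonisation through carboxyl activation as the mixed carboxylic–sulfonic anhydride and 4-exo-trig attack of the β-hydroxyl on the acyl carbon: no bond to the benzylic stereocenter is broken, so the R configuration is retained.

**Step 6**
Reactants: 8 3-hydroxy-2-[(2R)-2-methylbutanoyl]-6,6-bis(3-methylbut-2-en-1-yl)-5-(pyrrolidin-1-yl)cyclohexa-2,4-dien-1-one; 10 (R)-4-phenyloxetan-2-one (1.5 equiv)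
Product: 13 (4S)-5-hydroxy-6-[(2R)-2-methylbutanoyl]-8,8-bis(3-methylbut-2-en-1-yl)-4-phenyl-3,4-dihydro-2H-chromene-2,7(8H)-dione, via iminium carboxylate zwitterion 11 (not isolated), via cyclic N,O-ketal 12 (not isolated)
Conditions: MeCN, 4 Å MS, 45 °C; then MsOH (1.0 equiv), same pot, 0 °C to rt
Reagents that add atoms: none
Why: Proposed new method: the enamine carbon C4a of 8 attacks the benzylic carbon of lactone 10 in an SN2 reaction with alkyl–oxygen cleavage, which forms C4–C4a and leaves a carboxylate beside the C8a iminium ion (11); the carboxylate oxygen adds to that iminium carbon to form O1–C8a (12), and after N-protonation pyrrolidine is lost by E1cB-type elimination through the C5 enol to give the C4a=C8a enol lactone. The closest known reaction types are the Stork enamine alkylation with β-propiolactone (carboxyethylation by alkyl–oxygen opening) and acid-mediated exchange at a vinylogous amide carbon, merged here into a formal [4+2] annulation. Ring B closes by 6-exo-trig attack of the carboxylate on the exocyclic C=N+ bond. The new stereocenter C4 is controlled by the reagent alone: stereospecific inversion turns the R lactone carbon into 4S, and the transient C4a center is erased in the elimination. The step needs C-alkylation over O-alkylation and substitution over ionisation or decarboxylation of the lactone, which the soft neutral enamine carbon and the Lewis-acid-free first stage should secure; ring closure at C8a rather than at the C5 oxygen is favoured because the carboxylate meets an isolated iminium carbon there while C5 is an unreactive enol carbon, and because allylic strain around the now tetrasubstituted enamine makes the twisted amine the leaving group, while the acidic triketone hydroxyl and one equivalent of MsOH hold the freed amine as its salt so that it cannot open the product.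

**Compound list**
1 | phloroglucinol (benzene-1,3,5-triol) | Oc1cc(O)cc(O)c1 | starting material
2 | (R)-2-methylbutanoic acid | CC[C@@H](C)C(=O)O | starting material
3 | (R)-2-methylbutanoyl chloride | CC[C@@H](C)C(=O)Cl | intermediate
4 | (2R)-2-methyl-1-(2,4,6-trihydroxyphenyl)butan-1-one | CC[C@@H](C)C(=O)c1c(O)cc(O)cc1O | intermediate
5 | (2R)-1-(2,6-dihydroxy-4-methoxyphenyl)-2-methylbutan-1-one | CC[C@@H](C)C(=O)c1c(O)cc(OC)cc1O | intermediate
6 | prenyl bromide (1-bromo-3-methylbut-2-ene) | CC(C)=CCBr | starting material
7 | 3-hydroxy-5-methoxy-2-[(2R)-2-methylbutanoyl]-6,6-bis(3-methylbut-2-en-1-yl)cyclohexa-2,4-dien-1-one | CC[C@@H](C)C(=O)C1=C(O)C=C(OC)C(CC=C(C)C)(CC=C(C)C)C1=O | intermediate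
8 | 3-hydroxy-2-[(2R)-2-methylbutanoyl]-6,6-bis(3-methylbut-2-en-1-yl)-5-(pyrrolidin-1-yl)cyclohexa-2,4-dien-1-one | CC[C@@H](C)C(=O)C1=C(O)C=C(N2CCCC2)C(CC=C(C)C)(CC=C(C)C)C1=O | intermediate
9 | (R)-3-hydroxy-3-phenylpropanoic acid | OC(=O)C[C@@H](O)c1ccccc1 | starting material
10 | (R)-4-phenyloxetan-2-one | O=C1C[C@@H](O1)c1ccccc1 | intermediate
11 | 3-[2-hydroxy-3-[(2R)-2-methylbutanoyl]-5,5-bis(3-methylbut-2-en-1-yl)-4-oxo-6-(pyrrolidin-1-ium-1-ylidene)cyclohex-2-en-1-yl]-3-phenylpropanoate; benzylic carbon in the spatial sense of C4 of 13 (labelled 3R here only because the ring carbon is sp3), ring CH undefined | CC[C@@H](C)C(=O)C1=C(O)C([C@@H](CC(=O)[O-])c2ccccc2)C(=[N+]3CCCC3)C(CC=C(C)C)(CC=C(C)C)C1=O | intermediate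
12 | 5-hydroxy-6-[(2R)-2-methylbutanoyl]-8,8-bis(3-methylbut-2-en-1-yl)-4-phenyl-8a-(pyrrolidin-1-yl)-3,4,4a,8a-tetrahydro-2H-chromene-2,7(8H)-dione; C4 in the spatial sense of 13, C4a and C8a undefined | CC[C@@H](C)C(=O)C1=C(O)C2[C@H](c3ccccc3)CC(=O)OC2(N4CCCC4)C(CC=C(C)C)(CC=C(C)C)C1=O | intermediate
13 | (4S)-5-hydroxy-6-[(2R)-2-methylbutanoyl]-8,8-bis(3-methylbut-2-en-1-yl)-4-phenyl-3,4-dihydro-2H-chromene-2,7(8H)-dione | CC[C@@H](C)C(=O)C1=C(O)C2=C(OC(=O)C[C@H]2c2ccccc2)C(CC=C(C)C)(CC=C(C)C)C1=O | target

**Step count:** 6 steps in total.
**Longest linear sequence:** 5 steps (steps 1, 2, 3, 4, 6); step 5 is a one-step side branch.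

**Steps most likely to fail**

1. Step 6 (proposed new method). What may go wrong:
   - the enaminone may be alkylated at oxygen or react too slowly;
   - the benzylic C–O bond of the lactone may ionise, with erosion of configuration or decarboxylation to styrene;
   - the alkylated enaminone acid may close on the C5 side or fail to expel the amine;
   - the freed amine may open the product.

   Fallback by known chemistry, setting out from 7: mild hydrolysis of the enol ether (1 M HCl, THF, rt) should give the free trione 3,5-dihydroxy-2-[(2R)-2-methylbutanoyl]-6,6-bis(3-methylbut-2-en-1-yl)cyclohexa-2,4-dien-1-one F1. F1 is then annulated with (E)-cinnamic anhydride under isothiourea catalysis (HyperBTM, the enantiomer that delivers 4S, iPr2NEt, CH2Cl2, rt). C4a adds enantioselectively to the α,β-unsaturated acyl ammonium ion, and the lactone is closed by acyl transfer to the C8a enol oxygen, the one not held in the hydrogen bond to the side-chain carbonyl. The fallback returns to the route at 13.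

2. Step 3. What may go wrong: the second alkylation may go to the other free ring carbon (aromatic 3,5-diprenyl isomer) or to oxygen instead of geminally. Fallback, setting out from 5: monobromination (N-bromosuccinimide, 1.0 equiv, CH2Cl2, 0 °C) should give (2R)-1-(3-bromo-2,6-dihydroxy-4-methoxyphenyl)-2-methylbutan-1-one F2, in which only one ring carbon is free. Dearomatising bis-prenylation with 6 (NaOMe, MeOH) should then give 4-bromo-3-hydroxy-5-methoxy-2-[(2R)-2-methylbutanoyl]-6,6-bis(3-methylbut-2-en-1-yl)cyclohexa-2,4-dien-1-one F3. Hydrodebromination of the vinylic bromide (cat. Pd(PPh3)4, HCO2H, Et3N, DMF, 60 °C) returns to the route at 7.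

3. Step 4. What may go wrong: addition–elimination at the carbon next to the quaternary centre may be too slow, and the amine may condense at the side-chain carbonyl instead. Fallback, setting out from 4: the nitrogen is introduced before dearomatisation. Heating 4 with pyrrolidine (toluene, reflux, water separator) should exchange the non-chelated 4-hydroxyl through its keto tautomer, as in the Bucherer-type amination of phloroglucinol to 5-aminoresorcinols, to give (2R)-1-[2,6-dihydroxy-4-(pyrrolidin-1-yl)phenyl]-2-methylbutan-1-one F4. Geminal bis-prenylation of F4 with 6 (NaOMe, MeOH, as in step 3) returns to the route at 8.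

**Further compounds**
F1 | step 6 | 3,5-dihydroxy-2-[(2R)-2-methylbutanoyl]-6,6-bis(3-methylbut-2-en-1-yl)cyclohexa-2,4-dien-1-one | CC[C@@H](C)C(=O)C1=C(O)C=C(O)C(CC=C(C)C)(CC=C(C)C)C1=O
F2 | step 3 | (2R)-1-(3-bromo-2,6-dihydroxy-4-methoxyphenyl)-2-methylbutan-1-one | CC[C@@H](C)C(=O)c1c(O)cc(OC)c(Br)c1O
F3 | step 3 | 4-bromo-3-hydroxy-5-methoxy-2-[(2R)-2-methylbutanoyl]-6,6-bis(3-methylbut-2-en-1-yl)cyclohexa-2,4-dien-1-one | CC[C@@H](C)C(=O)C1=C(O)C(Br)=C(OC)C(CC=C(C)C)(CC=C(C)C)C1=O
F4 | step 4 | (2R)-1-[2,6-dihydroxy-4-(pyrrolidin-1-yl)phenyl]-2-methylbutan-1-one | CC[C@@H](C)C(=O)c1c(O)cc(N2CCCC2)cc1O
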